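A direct plan would cut the ester last: seco acid A3 would be joined to keto alcohol A4 by a mixed-anhydride esterification, then desilylated, oxidised at C5 and C7' and desilylated at C3.
It would grow the acid on a pyran template: cyclocondensation of a silyloxy diene with an α-methyl-β-benzyloxy aldehyde would give dihydropyranone A1, which would pass through acetal, carbinol, silyl ether and δ-lactone stages to pyrone lactone A2, opened to A3.
First weakness, the esterification of A3 with A4: an α-branched β-silyloxy acid must acylate a carbinol flanked by two methyl-bearing carbons and β to a ketone, so acylation is slow and ketene formation (C2 epimerisation), retro-aldol cleavage and β-elimination compete.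
Second weakness, the template stretch from A1 to A2: some ten acetal, redox and protecting-group operations form no skeletal bond, and two carbinol centres (C5, C7') are set under control only to be oxidised.
Third weakness, the opening of lactone A2 with exhaustive silylation and selective silyl ester hydrolysis: the seco acid tends to relactonise, and the C5 hydroxyl freed before the last oxidation can attack the hindered ester.

Retrosynthetic overview
- The ester oxygen on C5' lies β to two equivalent ketones (C3', C7'). This β-acyloxy ketone is read as an oxidised Evans–Tishchenko product, so C1(=O)–O5' is cut to aldehyde 27 and the unprotected keto diol 7; one oxidation then restores C3'=O and raises C7'.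
- The only ring, the 4-pyranone (O, C7–C11), is closed first, on a C5 carbinol. C3–C4 then comes from a boron anti aldol of pyrone ethyl ketone 19 and C2 from a hydroxyl-directed hydrogenation, so C4, C3 and C2 are all relayed from C6.
- C6 and C6' come from the D- and L-proline dimerisations of propanal, C4' from a Felkin-controlled pentanone aldol; carbinols that end as ketones (C5, C3', C7') are never controlled or protected.
- The design has no acylation of the hindered carbinol, no pyran template and no lactone to open; one silyl ether (C3) is carried to the end.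

Key step: step 16

Remark: C5' of the alkoxy part carries two identical (R)-arms and is not a stereocentre in the target, so the configurations at C3', C5', C7' and C5 in intermediates are immaterial. Locants C1–C11 (acid) and C1'–C9' (alkoxy part) are used throughout.

Step 1
Reactants: 1 propanal (2 equiv; one molecule as enamine donor, one as aldol acceptor)
Product: 3 (2S,3S)-2-methyl-3-(trimethylsilyloxy)pentanal, via hydroxy aldehyde 2 (not isolated)
Conditions: L-proline (10 mol%), DMF, 4 °C; then Me3SiCl, imidazole, 0 °C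
Reagents that add atoms: propanal (the second molecule of 1, as aldol acceptor), CCC=O; chlorotrimethylsilane, C[Si](C)(C)Cl
Why: Proline enamine catalysis (direct asymmetric aldol dimerisation of two molecules of propanal, anti-selective) should set aldehyde C2, the future C6', as S, and silylation in the same flask stops hemiacetal oligomerisation; the minor C3 epimer should share the C2 centre and is removed with the minor isomers at 7.

Step 2
Reactants: 4 pentan-3-one; 3 (2S,3S)-2-methyl-3-(trimethylsilyloxy)pentanal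
Product: 7 (4R,5R,6S,7S)-5,7-dihydroxy-4,6-dimethylnonan-3-one, via enol borinate 5 (not isolated), via silyl ether 6 (not isolated)
Conditions: (c-C6H11)2BCl, Et3N, Et2O, 0 °C; 3, −78 → −20 °C; H2O2, MeOH, pH 7 buffer; then citric acid, MeOH, rt
Reagents that add atoms: none
Why: Anti-selective boron aldol: the (E)-enol borinate should add through a chair transition state (C4'–C5' anti) with Felkin selectivity at the α-methyl aldehyde (C5'–C6' syn), which places the two methyl groups anti (C4' R, matching C6'); mild acidic methanolysis then frees the C7' hydroxyl.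

Step 3
Reactants: 1 propanal (2 equiv; one molecule as enamine donor, one as aldol acceptor)
Product: 9 (2R,3R)-2-methyl-3-(triethylsilyloxy)pentanal, via hydroxy aldehyde 8 (not isolated)
Conditions: D-proline (10 mol%), DMF, 4 °C; then Et3SiCl, imidazole, 0 °C
Reagents that add atoms: propanal (the second molecule of 1, as aldol acceptor), CCC=O; chlorotriethylsilane, CC[Si](Cl)(CC)CC
Why: The D-proline-catalysed aldol dimerisation of two molecules of propanal should give the mirror-image aldehyde, whose C2 becomes C6 of the acid; its C3 carbinol is the future C5 ketone, so both C3 epimers converge in step 9.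

Step 4
Reactants: 10 3-methylpentane-2,4-dione
Product: 11 (E)-4-methoxy-3-methylpent-3-en-2-one
Conditions: HC(OMe)3, MeOH, H2SO4 (cat.), rt
Reagents that add atoms: trimethyl orthoformate, COC(OC)OC
Why: Acid-catalysed enol ether formation with the orthoester can give only one regioisomer from the symmetric 1,3-diketone.

Step 5
Reactants: 11 (E)-4-methoxy-3-methylpent-3-en-2-one
Product: 13 (E)-5-methoxy-4-methylhex-4-en-3-one, via lithium enolate 12 (not isolated)
Conditions: LiN(i-Pr)2, THF, −78 °C; MeI, −78 → 0 °C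
Reagents that add atoms: iodomethane, CI
Why: Kinetic deprotonation of the vinylogous ester at its α′ methyl group and C-methylation of the lithium enolate should give the ethyl ketone.

Step 6
Reactants: 13 (E)-5-methoxy-4-methylhex-4-en-3-one; 9 (2R,3R)-2-methyl-3-(triethylsilyloxy)pentanal
Product: 15 (E)-6-hydroxy-2-methoxy-3,5,7-trimethyl-8-(triethylsilyloxy)dec-2-en-4-one (C7 and C8 as in 9; mixture at C5 and C6), via lithium enolate 14 (not isolated)
Conditions: 13, LiN(i-Pr)2, THF, −78 °C; then 9, −78 °C; AcOH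
Reagents that add atoms: none
Why: Aldol addition of the kinetic α′ lithium enolate to the α-chiral aldehyde at −78 °C forms C7–C8; the two new centres are not controlled because steps 7 and 8 erase them.

Step 7
Reactants: 15 the aldol adduct
Product: 16 (2E,7R,8R)-2-methoxy-3,5,7-trimethyl-8-(triethylsilyloxy)dec-2-ene-4,6-dione (C5 stereolabile)
Conditions: Dess–Martin periodinane, pyridine, CH2Cl2, rt
Reagents that add atoms: none
Why: Dess–Martin oxidation gives the 1,3-diketone, which enolises between its two carbonyls; C6 has only a silyloxy carbinol on its other side and should keep its configuration.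

Step 8
Reactants: 16 the 1,3-diketone
Product: 18 2-[(2R,3R)-3-hydroxypentan-2-yl]-3,5,6-trimethyl-4H-pyran-4-one, via pyrone silyl ether 17 (not isolated)
Conditions: TsOH·H2O (cat.), CH2Cl2, rt; then MeOH, rt
Reagents that add atoms: none
Why: Acid-mediated 4-pyranone synthesis: the enol oxygen on C7 adds 6-endo-trig to the β-methoxy enone and methanol is lost; methanol then cleaves the triethylsilyl ether, which is harmless once C7 and C9 are no longer ketones.

Step 9
Reactants: 18 the pyrone alcohol
Product: 19 3,5,6-trimethyl-2-[(2S)-3-oxopentan-2-yl]-4H-pyran-4-one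
Conditions: Dess–Martin periodinane, NaHCO3, CH2Cl2, 0 °C → rt
Reagents that add atoms: none
Why: Buffered Dess–Martin oxidation gives the ethyl ketone; C6 now lies between ketone and pyrone, but allylic 1,3-strain with the 3-methyl group of the ring should hold the C6–H bond in the ring plane (as in β-keto imides) and protect it kinetically.

Step 10
Reactants: 20 2-methylidenepropane-1,3-diol
Product: 21 2-[(triethylsilyloxy)methyl]prop-2-en-1-ol
Conditions: NaH (1 equiv), THF, 0 °C; Et3SiCl
Reagents that add atoms: chlorotriethylsilane, CC[Si](Cl)(CC)CC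
Why: Monosilylation of the symmetric diol through its sparingly soluble monosodium alkoxide should stop cleanly after one silyl group.

Step 11
Reactants: 21 the monosilyl ether
Product: 22 2-[(triethylsilyloxy)methyl]prop-2-enal
Conditions: MnO2, CH2Cl2, rt
Reagents that add atoms: none
Why: MnO2 oxidises the allylic alcohol selectively to the enal and leaves the silyl ether alone.

Step 12
Reactants: 19 the pyrone ethyl ketone; 22 2-[(triethylsilyloxy)methyl]prop-2-enal
Product: 24 (2S,4S,5R)-5-hydroxy-4-methyl-6-[(triethylsilyloxy)methyl]-2-(3,5,6-trimethyl-4-oxo-4H-pyran-2-yl)hept-6-en-3-one, via enol borinate 23 (not isolated)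
Conditions: (c-C6H11)2BCl (2.5 equiv), Me2NEt, Et2O, 0 °C; 22, −78 → −20 °C; H2O2, MeOH, pH 7 buffer, 0 °C
Reagents that add atoms: none
Why: Substrate-controlled boron anti aldol: the boron chloride and a small amine should enolise the ethyl CH2 (not the hindered, in-plane C6–H) to the (E)-enol borinate, whose chair transition state gives the 3,4-anti adduct on the enolate face away from the pyrone ring (4,6-anti), by analogy with the anti,anti aldols of α′-stereogenic ethyl ketones that carry an acyl-type group; the achiral enal has no bias of its own.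

Step 13
Reactants: 24 the allylic alcohol
Product: 25 (2S,4S,5S,6S)-5-hydroxy-4,6-dimethyl-7-(triethylsilyloxy)-2-(3,5,6-trimethyl-4-oxo-4H-pyran-2-yl)heptan-3-one
Conditions: H2 (40 atm), [Rh(nbd)(dppb)]BF4 (5 mol%; nbd = norbornadiene, dppb = 1,4-bis(diphenylphosphino)butane), CH2Cl2, rt
Reagents that add atoms: none
Why: Hydroxyl-directed hydrogenation with a cationic rhodium diphosphine catalyst: the C3 hydroxyl binds rhodium and delivers hydrogen to the 1,1-disubstituted alkene in the conformer that avoids allylic 1,2-strain with the CH2OSi group, which should give the 2,3-anti methyl centre as known for 2-substituted allylic alcohols and α-(hydroxyalkyl)acrylates.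

Step 14
Reactants: 25 the hydroxy ketone
Product: 26 (2S,4S,5S,6S)-4,6-dimethyl-5,7-bis(triethylsilyloxy)-2-(3,5,6-trimethyl-4-oxo-4H-pyran-2-yl)heptan-3-one
Conditions: Et3SiOTf, 2,6-lutidine, CH2Cl2, −78 °C
Reagents that add atoms: triethylsilyl trifluoromethanesulfonate, CC[Si](CC)(CC)OS(=O)(=O)C(F)(F)F
Why: Silyl triflate with a hindered pyridine base silylates the hindered C3 hydroxyl at low temperature, which blocks the only other β-hydroxy ketone (C3–OH/C5=O) before the Tishchenko step.

Step 15
Reactants: 26 the bis-silyl ether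
Product: 27 (2R,3S,4S,6S)-2,4-dimethyl-5-oxo-3-(triethylsilyloxy)-6-(3,5,6-trimethyl-4-oxo-4H-pyran-2-yl)heptanal
Conditions: (COCl)2, Me2SO, CH2Cl2, −78 → −40 °C; Et3N, −78 → −20 °C; used at once
Reagents that add atoms: none
Why: Swern conditions oxidise a primary triethylsilyl ether directly to the aldehyde (the chlorosulfonium ion cleaves the unhindered Si–O bond) and should leave the hindered secondary silyl ether at C3 untouched.

Step 16
Reactants: 27 the C1 aldehyde; 7 (4R,5R,6S,7S)-5,7-dihydroxy-4,6-dimethylnonan-3-one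
Product: 29 (3R,4S,6S,7S)-3,7-dihydroxy-4,6-dimethylnonan-5-yl (2R,3R,4S,6S)-2,4-dimethyl-5-oxo-3-(triethylsilyloxy)-6-(3,5,6-trimethyl-4-oxo-4H-pyran-2-yl)heptanoate (3',5'-anti; C5' as in 7), via hemiacetal 28 (not isolated)
Conditions: SmI2 (30 mol%, preactivated with PhCHO, 30 mol%), 7 (1.5 equiv), THF, −10 °C
Reagents that add atoms: none
Why: The trivalent samarium alkoxide formed from divalent SmI2 binds the C5' hydroxyl and the C3' ketone of 7, the alkoxide adds to aldehyde C1 of 27 to give hemiacetal 28, and hydride passes from C1 to C3' through a six-membered chair held by samarium, which forms the C1(=O)–O5' ester bond and the C3'–H bond in one event. The closest known reaction type is the Evans–Tishchenko reduction used as a fragment coupling of β-hydroxy ketones with α-branched aldehydes. No ring is closed. The only new centre, C3', should be set 1,3-anti to C5' by the chair and is erased in step 17, as is the stereogenicity of C5'. The step needs acylation of the hindered C5' hydroxyl beside the free C7' hydroxyl and reaction at the aldehyde beside ketones and the pyrone: only the C5' hemiacetal can reach a ketone through a six-membered ring, no base or acylating agent is present to start retro-aldol cleavage or β-elimination, and the C3 hydroxyl of 27 is silylated so that 27 cannot serve as its own hydroxy ketone. If hydride went to C5 of the acyl part instead, the product would still converge on 30 in step 17.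

Step 17
Reactants: 29 the ester diol
Product: 30 (4R,6R)-4,6-dimethyl-3,7-dioxononan-5-yl (2R,3R,4S,6S)-2,4-dimethyl-5-oxo-3-(triethylsilyloxy)-6-(3,5,6-trimethyl-4-oxo-4H-pyran-2-yl)heptanoate
Conditions: Dess–Martin periodinane, pyridine, CH2Cl2, 0 °C → rt
Reagents that add atoms: none
Why: Buffered Dess–Martin oxidation turns both carbinols (C3', C7') into ketones without a base strong enough for β-elimination of the acyloxy group, which makes the two arms identical.

Step 18
Reactants: 30 the silylated target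
Product: 31 (4R,6R)-4,6-dimethyl-3,7-dioxononan-5-yl (2R,3R,4S,6S)-3-hydroxy-2,4-dimethyl-5-oxo-6-(3,5,6-trimethyl-4-oxo-4H-pyran-2-yl)heptanoate
Conditions: HF·pyridine, pyridine, THF, 0 °C
Reagents that add atoms: none
Why: Buffered fluoride desilylation removes the C3 triethylsilyl ether under conditions that should avoid retro-aldol cleavage, β-elimination and epimerisation at C6.

Compound list
1 | propanal | CCC=O | starting material
2 | (2S,3S)-3-hydroxy-2-methylpentanal | O=C[C@@H](C)[C@@H](O)CC | intermediate (not isolated)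
3 | (2S,3S)-2-methyl-3-(trimethylsilyloxy)pentanal | O=C[C@@H](C)[C@@H](O[Si](C)(C)C)CC | intermediate
4 | pentan-3-one | CCC(=O)CC | starting material
5 | (E)-enol dicyclohexylborinate of pentan-3-one | CC/C(OB(C1CCCCC1)C1CCCCC1)=C\C | intermediate (not isolated)
6 | (4R,5R,6R,7S)-5-hydroxy-4,6-dimethyl-7-(trimethylsilyloxy)nonan-3-one | CCC(=O)[C@H](C)[C@H](O)[C@@H](C)[C@@H](O[Si](C)(C)C)CC | intermediate (not isolated)
7 | (4R,5R,6S,7S)-5,7-dihydroxy-4,6-dimethylnonan-3-one | CCC(=O)[C@H](C)[C@H](O)[C@@H](C)[C@@H](O)CC | intermediate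
8 | (2R,3R)-3-hydroxy-2-methylpentanal | O=C[C@H](C)[C@H](O)CC | intermediate (not isolated)
9 | (2R,3R)-2-methyl-3-(triethylsilyloxy)pentanal | O=C[C@H](C)[C@H](O[Si](CC)(CC)CC)CC | intermediate
10 | 3-methylpentane-2,4-dione | CC(=O)C(C)C(C)=O | starting material
11 | (E)-4-methoxy-3-methylpent-3-en-2-one | CO/C(C)=C(C)/C(C)=O | intermediate
12 | lithium α′-enolate of 11 | CO/C(C)=C(C)/C(=C)O[Li] | intermediate (not isolated)
13 | (E)-5-methoxy-4-methylhex-4-en-3-one | CO/C(C)=C(C)/C(=O)CC | intermediate
14 | lithium α′-enolate of 13 (enolate geometry not controlled) | CO/C(C)=C(C)/C(O[Li])=CC | intermediate (not isolated)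
15 | (E)-6-hydroxy-2-methoxy-3,5,7-trimethyl-8-(triethylsilyloxy)dec-2-en-4-one (C7 and C8 as in 9; mixture at C5 and C6) | CO/C(C)=C(C)/C(=O)C(C)C(O)[C@H](C)[C@H](O[Si](CC)(CC)CC)CC | intermediate
16 | (2E,7R,8R)-2-methoxy-3,5,7-trimethyl-8-(triethylsilyloxy)dec-2-ene-4,6-dione (C5 stereolabile) | CO/C(C)=C(C)/C(=O)C(C)C(=O)[C@H](C)[C@H](O[Si](CC)(CC)CC)CC | intermediate
17 | 3,5,6-trimethyl-2-[(2R,3R)-3-(triethylsilyloxy)pentan-2-yl]-4H-pyran-4-one | CC[C@@H](O[Si](CC)(CC)CC)[C@@H](C)c1oc(C)c(C)c(=O)c1C | intermediate (not isolated)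
18 | 2-[(2R,3R)-3-hydroxypentan-2-yl]-3,5,6-trimethyl-4H-pyran-4-one | CC[C@@H](O)[C@@H](C)c1oc(C)c(C)c(=O)c1C | intermediate
19 | 3,5,6-trimethyl-2-[(2S)-3-oxopentan-2-yl]-4H-pyran-4-one | CCC(=O)[C@@H](C)c1oc(C)c(C)c(=O)c1C | intermediate
20 | 2-methylidenepropane-1,3-diol | C=C(CO)CO | starting material
21 | 2-[(triethylsilyloxy)methyl]prop-2-en-1-ol | C=C(CO)CO[Si](CC)(CC)CC | intermediate
22 | 2-[(triethylsilyloxy)methyl]prop-2-enal | C=C(C=O)CO[Si](CC)(CC)CC | intermediate
23 | (E)-enol dicyclohexylborinate of 19 | C/C=C(/OB(C1CCCCC1)C1CCCCC1)[C@@H](C)c1oc(C)c(C)c(=O)c1C | intermediate (not isolated)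
24 | (2S,4S,5R)-5-hydroxy-4-methyl-6-[(triethylsilyloxy)methyl]-2-(3,5,6-trimethyl-4-oxo-4H-pyran-2-yl)hept-6-en-3-one | CC[Si](CC)(CC)OCC(=C)[C@H](O)[C@H](C)C(=O)[C@@H](C)c1oc(C)c(C)c(=O)c1C | intermediate
25 | (2S,4S,5S,6S)-5-hydroxy-4,6-dimethyl-7-(triethylsilyloxy)-2-(3,5,6-trimethyl-4-oxo-4H-pyran-2-yl)heptan-3-one | CC[Si](CC)(CC)OC[C@H](C)[C@H](O)[C@H](C)C(=O)[C@@H](C)c1oc(C)c(C)c(=O)c1C | intermediate
26 | (2S,4S,5S,6S)-4,6-dimethyl-5,7-bis(triethylsilyloxy)-2-(3,5,6-trimethyl-4-oxo-4H-pyran-2-yl)heptan-3-one | CC[Si](CC)(CC)OC[C@H](C)[C@H](O[Si](CC)(CC)CC)[C@H](C)C(=O)[C@@H](C)c1oc(C)c(C)c(=O)c1C | intermediate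
27 | (2R,3S,4S,6S)-2,4-dimethyl-5-oxo-3-(triethylsilyloxy)-6-(3,5,6-trimethyl-4-oxo-4H-pyran-2-yl)heptanal | O=C[C@H](C)[C@H](O[Si](CC)(CC)CC)[C@H](C)C(=O)[C@@H](C)c1oc(C)c(C)c(=O)c1C | intermediate
28 | mixed hemiacetal of 27 (C1) with the C5 hydroxyl of 7 (present as its samarium alkoxide) | CCC(=O)[C@H](C)[C@H](OC(O)[C@H](C)[C@H](O[Si](CC)(CC)CC)[C@H](C)C(=O)[C@@H](C)c1oc(C)c(C)c(=O)c1C)[C@@H](C)[C@@H](O)CC | intermediate (not isolated)
29 | (3R,4S,6S,7S)-3,7-dihydroxy-4,6-dimethylnonan-5-yl (2R,3R,4S,6S)-2,4-dimethyl-5-oxo-3-(triethylsilyloxy)-6-(3,5,6-trimethyl-4-oxo-4H-pyran-2-yl)heptanoate (3',5'-anti; C5' as in 7) | CC[C@@H](O)[C@H](C)[C@H](OC(=O)[C@H](C)[C@H](O[Si](CC)(CC)CC)[C@H](C)C(=O)[C@@H](C)c1oc(C)c(C)c(=O)c1C)[C@@H](C)[C@@H](O)CC | intermediate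
30 | (4R,6R)-4,6-dimethyl-3,7-dioxononan-5-yl (2R,3R,4S,6S)-2,4-dimethyl-5-oxo-3-(triethylsilyloxy)-6-(3,5,6-trimethyl-4-oxo-4H-pyran-2-yl)heptanoate | CCC(=O)[C@H](C)C(OC(=O)[C@H](C)[C@H](O[Si](CC)(CC)CC)[C@H](C)C(=O)[C@@H](C)c1oc(C)c(C)c(=O)c1C)[C@@H](C)C(=O)CC | intermediate
31 | (4R,6R)-4,6-dimethyl-3,7-dioxononan-5-yl (2R,3R,4S,6S)-3-hydroxy-2,4-dimethyl-5-oxo-6-(3,5,6-trimethyl-4-oxo-4H-pyran-2-yl)heptanoate | CCC(=O)[C@H](C)C(OC(=O)[C@H](C)[C@H](O)[C@H](C)C(=O)[C@@H](C)c1oc(C)c(C)c(=O)c1C)[C@@H](C)C(=O)CC | target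

Total step count: 18. Longest linear sequence: 13 (steps 4, 5, 6, 7, 8, 9, 12, 13, 14, 15, 16, 17, 18).

Steps most likely to fail

1. Step 12 (anti aldol of 19). The boron chloride may be held by the basic pyrone carbonyl, enolisation may stray to the C6–H or the ring methyl groups, or the 1,3-induction from C6 may be weak.
The fallback sets C3 and C4 before the ketone exists, brings in the pyrone as a preformed ring and methylates C6 last; it sets out from 1 and 4 and comes back at 26. Methyl (S)-3-hydroxy-2-methylpropanoate would be silylated (Et3SiCl, imidazole) to methyl (S)-2-methyl-3-(triethylsilyloxy)propanoate F1 and reduced (i-Bu2AlH, −78 °C) to (S)-2-methyl-3-(triethylsilyloxy)propanal F2. An L-proline-catalysed cross-aldol with propanal 1 (slow addition) should give (2S,3S,4S)-3-hydroxy-2,4-dimethyl-5-(triethylsilyloxy)pentanal F3 under catalyst control, silylated to (2S,3S,4S)-2,4-dimethyl-3,5-bis(triethylsilyloxy)pentanal F4. 2,3,5,6-Tetramethyl-4H-pyran-4-one F5 (from 4, acetic anhydride and polyphosphoric acid) would be lithiated at a 2-methyl group (LiN(SiMe3)2, THF, −78 °C) and added to F4 to give 2-[(3R,4S,5S)-2-hydroxy-3,5-dimethyl-4,6-bis(triethylsilyloxy)hexyl]-3,5,6-trimethyl-4H-pyran-4-one F6. Dess–Martin oxidation would give 3,5,6-trimethyl-2-[(3S,4S,5S)-3,5-dimethyl-2-oxo-4,6-bis(triethylsilyloxy)hexyl]-4H-pyran-4-one F7, and C-methylation at C6 (NaH, 1 equiv, MeI) would give 26. The price is a separation from its C6 epimer, which would be recycled by base equilibration.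

2. Step 16 (Evans–Tishchenko union). Hemiacetal formation at the hindered C5' hydroxyl may be slow, and ring-chain tautomerism of the δ-hydroxy ketone in 7 (closure of the C7' hydroxyl onto C3') may withhold the free β-hydroxy ketone, so that 27 is lost to intramolecular aldol addition (C6 onto C1); the acyl group may also migrate in 29.
The fallback is acylation of a mono-protected alcohol; it sets out from 27 and comes back at 30. Oxidation (NaClO2, NaH2PO4, 2-methylbut-2-ene) would give (2R,3R,4S,6S)-2,4-dimethyl-5-oxo-3-(triethylsilyloxy)-6-(3,5,6-trimethyl-4-oxo-4H-pyran-2-yl)heptanoic acid F8. Esterification (2-methyl-6-nitrobenzoic anhydride, DMAP, Et3N) with silyl ether 6, isolated from step 2 before the acid treatment, would give the ester of F8 with the C5 hydroxyl of 6, F9. Citric acid in methanol would free the (4R,6S,7S)-7-hydroxy-4,6-dimethyl-3-oxononan-5-yl ester F10, and Dess–Martin oxidation would give 30.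

3. Step 13 (directed hydrogenation). The facial selectivity may be poor, or rhodium may isomerise the allylic silyl ether to an enol ether.
The fallback buys C2 instead of setting it; it sets out from 19 and comes back at 25. Enol borinate 23 would be added to aldehyde F2 (made as in the fallback for step 12) to give 25 directly; here the ketone must override the Felkin preference of the aldehyde.

Further compounds
F1 | step 12 | methyl (S)-2-methyl-3-(triethylsilyloxy)propanoate | COC(=O)[C@@H](C)CO[Si](CC)(CC)CC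
F2 | step 12 | (S)-2-methyl-3-(triethylsilyloxy)propanal | O=C[C@@H](C)CO[Si](CC)(CC)CC
F3 | step 12 | (2S,3S,4S)-3-hydroxy-2,4-dimethyl-5-(triethylsilyloxy)pentanal | O=C[C@@H](C)[C@@H](O)[C@@H](C)CO[Si](CC)(CC)CC
F4 | step 12 | (2S,3S,4S)-2,4-dimethyl-3,5-bis(triethylsilyloxy)pentanal | O=C[C@@H](C)[C@@H](O[Si](CC)(CC)CC)[C@@H](C)CO[Si](CC)(CC)CC
F5 | step 12 | 2,3,5,6-tetramethyl-4H-pyran-4-one | Cc1oc(C)c(C)c(=O)c1C
F6 | step 12 | 2-[(3R,4S,5S)-2-hydroxy-3,5-dimethyl-4,6-bis(triethylsilyloxy)hexyl]-3,5,6-trimethyl-4H-pyran-4-one (mixture at the new carbinol) | Cc1oc(CC(O)[C@@H](C)[C@@H](O[Si](CC)(CC)CC)[C@@H](C)CO[Si](CC)(CC)CC)c(C)c(=O)c1C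
F7 | step 12 | 3,5,6-trimethyl-2-[(3S,4S,5S)-3,5-dimethyl-2-oxo-4,6-bis(triethylsilyloxy)hexyl]-4H-pyran-4-one | Cc1oc(CC(=O)[C@@H](C)[C@@H](O[Si](CC)(CC)CC)[C@@H](C)CO[Si](CC)(CC)CC)c(C)c(=O)c1C
F8 | step 16 | (2R,3R,4S,6S)-2,4-dimethyl-5-oxo-3-(triethylsilyloxy)-6-(3,5,6-trimethyl-4-oxo-4H-pyran-2-yl)heptanoic acid | OC(=O)[C@H](C)[C@H](O[Si](CC)(CC)CC)[C@H](C)C(=O)[C@@H](C)c1oc(C)c(C)c(=O)c1C
F9 | step 16 | ester of F8 with the C5 hydroxyl of 6 | CCC(=O)[C@H](C)[C@H](OC(=O)[C@H](C)[C@H](O[Si](CC)(CC)CC)[C@H](C)C(=O)[C@@H](C)c1oc(C)c(C)c(=O)c1C)[C@@H](C)[C@@H](O[Si](C)(C)C)CC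
F10 | step 16 | (4R,6S,7S)-7-hydroxy-4,6-dimethyl-3-oxononan-5-yl ester of F8 | CCC(=O)[C@H](C)[C@H](OC(=O)[C@H](C)[C@H](O[Si](CC)(CC)CC)[C@H](C)C(=O)[C@@H](C)c1oc(C)c(C)c(=O)c1C)[C@@H](C)[C@@H](O)CC
F0 | step 13 | none | none
A1 | direct plan | (2R,3R)-2-[(S)-1-(benzyloxy)propan-2-yl]-3,5-dimethyl-2,3-dihydro-4H-pyran-4-one | CC1=CO[C@H]([C@@H](C)COCc2ccccc2)[C@@H](C)C1=O
A2 | direct plan | δ-lactone (C1 to O–C5) of the 3-(tert-butyldimethylsilyloxy) acid with the 1-(3,5,6-trimethyl-4-oxo-4H-pyran-2-yl)ethyl side chain | O=C1[C@H](C)[C@H](O[Si](C)(C)C(C)(C)C)[C@H](C)[C@@H]([C@@H](C)c2oc(C)c(C)c(=O)c2C)O1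
A3 | direct plan | 3-(tert-butyldimethylsilyloxy)-2,4-dimethyl-5-(triethylsilyloxy)-6-(3,5,6-trimethyl-4-oxo-4H-pyran-2-yl)heptanoic acid (2,3-anti, 3,4-anti, 4,5-anti, 5,6-syn) | OC(=O)[C@H](C)[C@H](O[Si](C)(C)C(C)(C)C)[C@H](C)[C@H](O[Si](CC)(CC)CC)[C@@H](C)c1oc(C)c(C)c(=O)c1C
A4 | direct plan | (4R,5R,6R,7R)-5-hydroxy-4,6-dimethyl-7-(triethylsilyloxy)nonan-3-one | CCC(=O)[C@H](C)[C@H](O)[C@@H](C)[C@H](O[Si](CC)(CC)CC)CC
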